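The synthesis rests on cutting the bond between ring B carbon C1 and its carboxyl carbon (ring B numbered as in orsellinic acid). C1 lies ortho to the free C2 hydroxyl, para to the C4 depside oxygen and beside the C6 methyl, exactly where a magnesium phenoxide delivers formaldehyde. One operation therefore turns an unprotected orcinol monoester into the salicylaldehyde, which chlorite then oxidises to the acid. The precursor is the 3-hydroxy-5-methylphenyl ester of the ring A acid, its phenol masked as a benzyl ether and its side-chain ketone as a dioxolane, so that the ring B hydroxyl is the only site able to bind magnesium and no enolisable carbonyl is exposed.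

Key step: step 8

Remark: the target has no stereocentre and no configured double bond. Ring A is the benzoyl ring carrying the methoxy group and the 2-oxononyl chain; ring B is the orsellinic acid ring (C1 carboxyl-bearing, C2 hydroxyl, C4 depside oxygen, C6 methyl).
Remark: salts of a product that are only protonated at work-up are not numbered separately; orcinol is used in anhydrous form.

Step 1
Reactants: 1 methyl orsellinate (methyl 2,4-dihydroxy-6-methylbenzoate)
Product: 2 methyl 2-hydroxy-4-methoxy-6-methylbenzoate
Conditions: MeI (1.05 equiv), K2CO3 (1.1 equiv), acetone, 40 °C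
Reagents that add atoms: iodomethane, CI
Why: Williamson etherification should occur only at the C4 hydroxyl, because the C2 hydroxyl is held in a hydrogen bond to the ester carbonyl and is both less acidic and less nucleophilic.

Step 2
Reactants: 2 methyl 2-hydroxy-4-methoxy-6-methylbenzoate
Product: 3 methyl 2-(benzyloxy)-4-methoxy-6-methylbenzoate
Conditions: BnBr (1.3 equiv), K2CO3 (2 equiv), DMF, 60 °C
Reagents that add atoms: benzyl bromide, BrCc1ccccc1
Why: Williamson etherification in a polar aprotic solvent with heat overcomes the chelated phenol, and the benzyl ether is chosen because it should survive amide base, hot hydroxide, the magnesium step and chlorite and leaves by hydrogenolysis.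

Step 3
Reactants: 4 octanoyl chloride
Product: 5 N-methoxy-N-methyloctanamide
Conditions: MeNHOMe·HCl (1.1 equiv), Et3N (2.3 equiv), CH2Cl2, 0 °C → rt
Reagents that add atoms: N,O-dimethylhydroxylamine hydrochloride, CNOC.Cl
Why: Nucleophilic acyl substitution of the acid chloride by the hydroxylamine (Weinreb amide formation) should be clean, with Et3N taking up both equivalents of HCl.

Step 4
Reactants: 3 methyl 2-(benzyloxy)-4-methoxy-6-methylbenzoate; 5 N-methoxy-N-methyloctanamide
Product: 8 methyl 2-(benzyloxy)-4-methoxy-6-(2-oxononyl)benzoate, via benzylic lithium species 6 (not isolated), via tetrahedral lithium alkoxide 7 (not isolated)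
Conditions: 3 added to LiN(iPr)2 (1.3 equiv), THF, −78 °C; then 5 (1.3 equiv), −78 → −40 °C; aq. NH4Cl
Reagents that add atoms: none
Why: Lateral lithiation of the ortho-toluate gives an ester-stabilised benzylic carbanion whose acylation by the Weinreb amide stops at the chelated tetrahedral adduct, so the ketone is released only on quench and neither over-addition nor enolate chemistry of the product can take place.

Step 5
Reactants: 8 methyl 2-(benzyloxy)-4-methoxy-6-(2-oxononyl)benzoate
Product: 9 methyl 2-(benzyloxy)-6-[(2-heptyl-1,3-dioxolan-2-yl)methyl]-4-methoxybenzoate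
Conditions: Me3SiOCH2CH2OSiMe3 (2 equiv), Me3SiOTf (5 mol %), CH2Cl2, −78 → −20 °C; pyridine, aq. NaHCO3
Reagents that add atoms: 1,2-bis(trimethylsilyloxy)ethane, C[Si](C)(C)OCCO[Si](C)(C)C
Why: Silyl-transfer (Noyori) ketalisation is driven by formation of hexamethyldisiloxane and runs cold and aprotic, which should keep the ortho ester from closing onto the ketone enol to an isocoumarin, as it may under hot protic acid.

Step 6
Reactants: 9 methyl 2-(benzyloxy)-6-[(2-heptyl-1,3-dioxolan-2-yl)methyl]-4-methoxybenzoate
Product: 10 2-(benzyloxy)-6-[(2-heptyl-1,3-dioxolan-2-yl)methyl]-4-methoxybenzoic acid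
Conditions: KOH (10 equiv), DMSO–H2O (4:1), 90 °C; then 1 M HCl at 0 °C to pH 4–5
Reagents that add atoms: potassium hydroxide, [K+].[OH-]
Why: Saponification of the doubly ortho-substituted methyl ester needs poorly solvated hydroxide in hot aqueous DMSO, conditions to which the dioxolane and both ethers are inert, and the cold, weakly acidic work-up should spare the ketal.

Step 7
Reactants: 10 2-(benzyloxy)-6-[(2-heptyl-1,3-dioxolan-2-yl)methyl]-4-methoxybenzoic acid; 11 orcinol (5-methylbenzene-1,3-diol)
Product: 13 3-hydroxy-5-methylphenyl 2-(benzyloxy)-6-[(2-heptyl-1,3-dioxolan-2-yl)methyl]-4-methoxybenzoate, via acid chloride 12 (not isolated)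
Conditions: Me2C=C(Cl)NMe2 (1.1 equiv), CH2Cl2, 0 °C → rt; then added to 11 (4 equiv), Et3N (2 equiv), DMAP (0.2 equiv), THF, 0 → 40 °C
Reagents that add atoms: none
Why: The chloroenamine converts the acid into its chloride without releasing HCl, so the dioxolane is not exposed to acid, and DMAP-catalysed acylation (nucleophilic acyl substitution) of a fourfold excess of the symmetric diol should give mainly the monoester, the surplus orcinol being washed out with water.

Step 8
Reactants: 13 3-hydroxy-5-methylphenyl 2-(benzyloxy)-6-[(2-heptyl-1,3-dioxolan-2-yl)methyl]-4-methoxybenzoate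
Product: 16 4-formyl-3-hydroxy-5-methylphenyl 2-(benzyloxy)-6-[(2-heptyl-1,3-dioxolan-2-yl)methyl]-4-methoxybenzoate, via chloromagnesium phenoxide 14 (not isolated), via salicyl alcohol 15 (not isolated)
Conditions: MgCl2 (anhydrous, 2 equiv), Et3N (4 equiv), (CH2O)n (6 equiv), THF, reflux; then cold 0.5 M HCl to pH 4
Reagents that add atoms: paraformaldehyde (reacts as formaldehyde), C=O
Why: Et3N and MgCl2 convert the only free phenol into chloromagnesium phenoxide 14, magnesium-bound formaldehyde is delivered through a six-membered cyclic transition state to an ortho carbon, and rearomatisation gives the magnesium chelate of salicyl alcohol 15. Hydride transfer from this benzylic alkoxide to a second formaldehyde (an Oppenauer-type redox) then gives the aldehyde and methanol. The closest known reaction is the magnesium-mediated ortho-specific formylation of phenols (Casnati–Skattebøl conditions), applied here to a phenol that carries a hindered aryl ester. No ring is closed and no stereocentre is formed. The step needs ortho rather than para attack, which the magnesium chelate enforces (C5 stays untouched), and attack at ring B C1 rather than C3: C1 has the small methyl as neighbour and receives resonance donation from the para acyloxy oxygen, whereas C3 sits between the two oxygens, is inductively deactivated and is flanked by the bulky 2,6-disubstituted aroyloxy group. Ring A has no free phenol, the dioxolane removes the enolisable ketone that MgCl2 and Et3N could otherwise hydroxymethylate, and the doubly ortho-substituted ester should be too hindered for acyl transfer.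

Step 9
Reactants: 16 4-formyl-3-hydroxy-5-methylphenyl 2-(benzyloxy)-6-[(2-heptyl-1,3-dioxolan-2-yl)methyl]-4-methoxybenzoate
Product: 17 4-({2-(benzyloxy)-6-[(2-heptyl-1,3-dioxolan-2-yl)methyl]-4-methoxybenzoyl}oxy)-2-hydroxy-6-methylbenzoic acid
Conditions: NaClO2 (3 equiv), NaH2PO4 (4 equiv), 2-methyl-2-butene (20 equiv), t-BuOH–THF–H2O, 0 °C → rt
Reagents that add atoms: sodium chlorite, [Na+].[O-]Cl=O
Why: In this Pinnick (Lindgren) oxidation chlorous acid adds to the aldehyde and the adduct fragments to the acid and HOCl, which the large excess of alkene should trap before it chlorinates the electron-rich rings, while the phosphate buffer is mild enough for the dioxolane, whose partial loss would be harmless at this point.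

Step 10
Reactants: 17 4-({2-(benzyloxy)-6-[(2-heptyl-1,3-dioxolan-2-yl)methyl]-4-methoxybenzoyl}oxy)-2-hydroxy-6-methylbenzoic acid
Product: 19 2-hydroxy-4-{[2-hydroxy-4-methoxy-6-(2-oxononyl)benzoyl]oxy}-6-methylbenzoic acid (target), via keto acid benzyl ether 18 (not isolated)
Conditions: 1 M aq. HCl–THF (1:3), rt; then 10% Pd/C, H2 (1 atm), same flask, rt
Reagents that add atoms: water, O
Why: Acid-catalysed hydrolysis of the dialkyl ketone dioxolane through its oxocarbenium ion is followed in the same flask by palladium-catalysed hydrogenolysis of the benzyl ether, to which the dialkyl ketone, the aryl ester, the carboxylic acid and both arenes should be inert at one atmosphere.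

Compound list
1 | methyl orsellinate (methyl 2,4-dihydroxy-6-methylbenzoate) | COC(=O)c1c(C)cc(O)cc1O | starting material
2 | methyl 2-hydroxy-4-methoxy-6-methylbenzoate | COC(=O)c1c(C)cc(OC)cc1O | intermediate
3 | methyl 2-(benzyloxy)-4-methoxy-6-methylbenzoate | COC(=O)c1c(C)cc(OC)cc1OCc1ccccc1 | intermediate
4 | octanoyl chloride | CCCCCCCC(=O)Cl | starting material
5 | N-methoxy-N-methyloctanamide | CCCCCCCC(=O)N(C)OC | intermediate
6 | benzylic lithium species of 3 (methyl 2-(benzyloxy)-6-(lithiomethyl)-4-methoxybenzoate; in situ) | [Li]Cc1cc(OC)cc(OCc2ccccc2)c1C(=O)OC | intermediate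
7 | tetrahedral lithium alkoxide from 6 and 5 (lithium salt of the N-methoxy-N-methyl hemiaminal; in situ) | CCCCCCCC(O[Li])(Cc1cc(OC)cc(OCc2ccccc2)c1C(=O)OC)N(C)OC | intermediate
8 | methyl 2-(benzyloxy)-4-methoxy-6-(2-oxononyl)benzoate | CCCCCCCC(=O)Cc1cc(OC)cc(OCc2ccccc2)c1C(=O)OC | intermediate
9 | methyl 2-(benzyloxy)-6-[(2-heptyl-1,3-dioxolan-2-yl)methyl]-4-methoxybenzoate | CCCCCCCC1(Cc2cc(OC)cc(OCc3ccccc3)c2C(=O)OC)OCCO1 | intermediate
10 | 2-(benzyloxy)-6-[(2-heptyl-1,3-dioxolan-2-yl)methyl]-4-methoxybenzoic acid | CCCCCCCC1(Cc2cc(OC)cc(OCc3ccccc3)c2C(=O)O)OCCO1 | intermediate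
11 | orcinol (5-methylbenzene-1,3-diol) | Cc1cc(O)cc(O)c1 | starting material
12 | 2-(benzyloxy)-6-[(2-heptyl-1,3-dioxolan-2-yl)methyl]-4-methoxybenzoyl chloride (in situ) | CCCCCCCC1(Cc2cc(OC)cc(OCc3ccccc3)c2C(Cl)=O)OCCO1 | intermediate
13 | 3-hydroxy-5-methylphenyl 2-(benzyloxy)-6-[(2-heptyl-1,3-dioxolan-2-yl)methyl]-4-methoxybenzoate | CCCCCCCC1(Cc2cc(OC)cc(OCc3ccccc3)c2C(=O)Oc2cc(C)cc(O)c2)OCCO1 | intermediate
14 | chloromagnesium phenoxide of 13 (in situ) | CCCCCCCC1(Cc2cc(OC)cc(OCc3ccccc3)c2C(=O)Oc2cc(C)cc(O[Mg]Cl)c2)OCCO1 | intermediate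
15 | 3-hydroxy-4-(hydroxymethyl)-5-methylphenyl 2-(benzyloxy)-6-[(2-heptyl-1,3-dioxolan-2-yl)methyl]-4-methoxybenzoate (present as its magnesium chelate, drawn neutral; in situ) | CCCCCCCC1(Cc2cc(OC)cc(OCc3ccccc3)c2C(=O)Oc2cc(C)c(CO)c(O)c2)OCCO1 | intermediate
16 | 4-formyl-3-hydroxy-5-methylphenyl 2-(benzyloxy)-6-[(2-heptyl-1,3-dioxolan-2-yl)methyl]-4-methoxybenzoate | CCCCCCCC1(Cc2cc(OC)cc(OCc3ccccc3)c2C(=O)Oc2cc(C)c(C=O)c(O)c2)OCCO1 | intermediate
17 | 4-({2-(benzyloxy)-6-[(2-heptyl-1,3-dioxolan-2-yl)methyl]-4-methoxybenzoyl}oxy)-2-hydroxy-6-methylbenzoic acid | CCCCCCCC1(Cc2cc(OC)cc(OCc3ccccc3)c2C(=O)Oc2cc(C)c(C(=O)O)c(O)c2)OCCO1 | intermediate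
18 | 4-{[2-(benzyloxy)-4-methoxy-6-(2-oxononyl)benzoyl]oxy}-2-hydroxy-6-methylbenzoic acid (in situ) | CCCCCCCC(=O)Cc1cc(OC)cc(OCc2ccccc2)c1C(=O)Oc1cc(C)c(C(=O)O)c(O)c1 | intermediate
19 | 2-hydroxy-4-{[2-hydroxy-4-methoxy-6-(2-oxononyl)benzoyl]oxy}-6-methylbenzoic acid | CCCCCCCC(=O)Cc1cc(OC)cc(O)c1C(=O)Oc1cc(C)c(C(=O)O)c(O)c1 | target

Total step count: 10. Longest linear sequence: 9 steps (steps 1, 2 and 4 to 10, from 1 to 19); step 3 is a one-step side branch.

Steps most likely to fail

Step 8. Three processes may spoil it: attack at C3 between the two oxygens in competition with C1; arrest at the hydroxymethyl stage, or diversion of the benzylic intermediate to methoxymethyl or diarylmethane by-products, because the acyloxy group lowers the nucleophilicity of the phenoxide; and transfer of the aroyl group from one molecule to the phenoxide of another. The fallback brings the formyl carbon in on ring B instead of installing it late. Setting out from acid 10, acid chloride 12 is generated as in step 7 and added to purchased 2,4-dihydroxy-6-methylbenzaldehyde (Cc1cc(O)cc(O)c1C=O, 1.5 equiv) with Et3N and DMAP in THF at 0 °C. The C2 hydroxyl of that aldehyde is held in a hydrogen bond to the formyl group, so acylation should occur at the more acidic C4 hydroxyl and give 16 directly, where the route is rejoined. This fallback makes no new compound (F0).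

Step 7. Double acylation of orcinol, slow acyl transfer from the doubly ortho-substituted acid chloride, or attack of a dioxolane oxygen on the acyl chloride followed by lactonisation may erode the step. The fallback replaces both the activation and the statistical element. Orcinol 11 is monosilylated (tBuMe2SiCl 1 equiv, imidazole, DMF) to 3-[(tert-butyldimethylsilyl)oxy]-5-methylphenol F1. Acid 10 is then coupled to F1 by Steglich esterification (EDC·HCl, DMAP, CH2Cl2, rt) to give 3-[(tert-butyldimethylsilyl)oxy]-5-methylphenyl 2-(benzyloxy)-6-[(2-heptyl-1,3-dioxolan-2-yl)methyl]-4-methoxybenzoate F2. Bu4NF buffered with AcOH (THF, 0 °C) removes the silyl group and returns the route to 13.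

Step 10. Once the ketone is unmasked in aqueous mineral acid, its enol may close onto the aryl ester and expel ring B (isocoumarin formation), or the depside bond may be hydrolysed. The fallback separates the two unmaskings and avoids mineral acid. From 17, neutral hydrogenolysis (H2, 10% Pd/C, EtOAc, rt) gives 4-({2-[(2-heptyl-1,3-dioxolan-2-yl)methyl]-6-hydroxy-4-methoxybenzoyl}oxy)-2-hydroxy-6-methylbenzoic acid F3. The dioxolane of F3 is then removed under buffered conditions (pyridinium p-toluenesulfonate, acetone–H2O, 40 °C) with close monitoring, so that acid contact is limited to this last operation, giving 19.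

Further compounds
F0 | step 8 | none | none
F1 | step 7 | 3-[(tert-butyldimethylsilyl)oxy]-5-methylphenol | Cc1cc(O)cc(O[Si](C)(C)C(C)(C)C)c1
F2 | step 7 | 3-[(tert-butyldimethylsilyl)oxy]-5-methylphenyl 2-(benzyloxy)-6-[(2-heptyl-1,3-dioxolan-2-yl)methyl]-4-methoxybenzoate | CCCCCCCC1(Cc2cc(OC)cc(OCc3ccccc3)c2C(=O)Oc2cc(C)cc(O[Si](C)(C)C(C)(C)C)c2)OCCO1
F3 | step 10 | 4-({2-[(2-heptyl-1,3-dioxolan-2-yl)methyl]-6-hydroxy-4-methoxybenzoyl}oxy)-2-hydroxy-6-methylbenzoic acid | CCCCCCCC1(Cc2cc(OC)cc(O)c2C(=O)Oc2cc(C)c(C(=O)O)c(O)c2)OCCO1
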